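Ring C of the flavone is disconnected at C2–C3 and O1–C8a. In ring A, the acyl-bearing C4a lies between two oxygen-bearing carbons (C5–OH and C8a–O1) with the C7 methoxy opposite, so a 2,6-difluoro-4-methoxyphenyl methoxymethyl ketone, whose two fluorines are equivalent, supplies ring A whichever fluorine leaves. In one operation its enolate is aroylated at carbon by 2,3,4,6-tetramethoxybenzoyl chloride (ring B as a masked quinone) and the enolate oxygen of the resulting diketone displaces one fluoride to close ring C. The surviving C5 fluoride is then exchanged for hydroxyl and ring B is oxidised to the quinone.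

Key step: step 4

Remarks on the chemistry:
- Flavone numbering is used for the chromone (O1, C2, C3, C4, C4a, C5 to C8, C8a) and primed numbers for ring B.
- The target has no stereocentre.
- The quinone carbonyls correspond to C3′ and C6′ of a 2,3,4,6-tetramethoxyphenyl group, the only para pair of methoxy groups in that ring.
- N,2-Dimethoxy-N-methylacetamide is assumed to be a purchasable reagent; it is otherwise one step from methoxyacetyl chloride and MeNHOMe·HCl.

Step 1
Reactants: 1 3,5-difluoroanisole; 2 N,2-dimethoxy-N-methylacetamide
Product: 4 1-(2,6-difluoro-4-methoxyphenyl)-2-methoxyethanone, via difluoroaryllithium 3 (not isolated)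
Conditions: n-BuLi, THF, −78 °C; then 2, −78 to −20 °C; aq. HCl
Reagents that add atoms: none
Why: Directed ortho-lithiation removes the most acidic ring hydrogen, the one flanked by both fluorines, and the Weinreb ketone synthesis then stops at the ketone because the chelated tetrahedral adduct survives until the quench; keeping 3 at −78 °C prevents loss of LiF to an aryne.

Step 2
Reactants: 5 1,2,3,5-tetramethoxybenzene
Product: 7 2,3,4,6-tetramethoxybenzoic acid, via tetramethoxyaryllithium 6 (not isolated)
Conditions: n-BuLi, TMEDA, THF, 0 °C to rt; then CO2, −78 °C to rt; aq. HCl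
Reagents that add atoms: carbon dioxide, O=C=O
Why: Directed ortho-metalation between two methoxy groups followed by carboxylation of the aryllithium; the two ring hydrogens of 5 are equivalent, so only one aryllithium can form.

Step 3
Reactants: 7 2,3,4,6-tetramethoxybenzoic acid
Product: 8 2,3,4,6-tetramethoxybenzoyl chloride
Conditions: (COCl)2, DMF (cat.), CH2Cl2, 0 °C to rt; evaporate, use crude
Reagents that add atoms: oxalyl chloride, O=C(Cl)C(=O)Cl
Why: Acid chloride formation through the catalytic chloroiminium species runs cold and without Lewis acid, so the electron-rich ring and its ortho-methoxy groups should be untouched.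

Step 4
Reactants: 4 1-(2,6-difluoro-4-methoxyphenyl)-2-methoxyethanone; 8 2,3,4,6-tetramethoxybenzoyl chloride
Product: 10 5-fluoro-3,7-dimethoxy-2-(2,3,4,6-tetramethoxyphenyl)chromen-4-one, via diketone 9 (not isolated)
Conditions: MgBr2·OEt2, i-Pr2NEt, CH2Cl2, 0 °C to rt; 1 M HCl wash, evaporate; then K2CO3, DMF, 60 °C
Reagents that add atoms: none
Why: MgBr2·OEt2 chelates the carbonyl and α-methoxy oxygens of 4 so that i-Pr2NEt can deprotonate it (soft enolisation), and the magnesium enolate is acylated at carbon by 8 to form C2–C3; after removal of magnesium, K2CO3 turns crude diketone 9 into its enolate, whose oxygen on the ring B carbonyl carbon (future O1) adds to a fluorine-bearing carbon of ring A (future C8a), and the Meisenheimer adduct expels fluoride. The closest known reaction type is acylation of a ketone or β-dicarbonyl enolate followed by cyclising displacement of an ortho-fluoride, the usual entry to 4-quinolones and chromones from ortho-fluoroaryl ketones. Ring C closes as a six-membered ring by intramolecular nucleophilic aromatic substitution (6-exo-trig with respect to the C8a=C8 π bond of ring A), the charge of the adduct being delocalised into the C4 carbonyl. No stereocentre is formed, and the labile stereocentre at C3 of 9 is erased on cyclisation. C- over O-acylation is secured by the magnesium chelate, O- over C-arylation by geometry (attack through C3 would need a four-membered ring), and site selectivity in ring A is not an issue because the two fluorines are equivalent, ortho to the carbonyl and meta to the C7 methoxy. Cyclising at 60 °C keeps DMF from releasing dimethylamine, which could displace the remaining activated C5 fluoride.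

Step 5
Reactants: 10 5-fluoro-3,7-dimethoxy-2-(2,3,4,6-tetramethoxyphenyl)chromen-4-one
Product: 12 5-hydroxy-3,7-dimethoxy-2-(2,3,4,6-tetramethoxyphenyl)chromen-4-one, via sulfonylethyl ether 11 (not isolated)
Conditions: MeSO2CH2CH2OH, NaH, DMF, 0 °C to rt; aq. HCl
Reagents that add atoms: 2-(methylsulfonyl)ethanol, CS(=O)(=O)CCO
Why: Nucleophilic aromatic substitution of the C5 fluoride (ortho to the C4 carbonyl, meta to both ring A oxygens) by the alkoxide, then base-induced E1cB loss of methyl vinyl sulfone from 11, is a known hydroxide-surrogate protocol for activated aryl fluorides; the product forms as the unreactive chelated phenoxide, which should protect it from further attack.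

Step 6
Reactants: 12 5-hydroxy-3,7-dimethoxy-2-(2,3,4,6-tetramethoxyphenyl)chromen-4-one
Product: 13 2-(5-hydroxy-3,7-dimethoxy-4-oxo-4H-chromen-2-yl)-3,5-dimethoxycyclohexa-2,5-diene-1,4-dione (CNP0259413.0)
Conditions: (NH4)2Ce(NO3)6, MeCN–H2O (3:1), 0 °C
Reagents that add atoms: water, O
Why: Oxidative demethylation of a para-dimethoxyarene by tetravalent cerium should act on ring B, the most electron-rich ring and twisted out of conjugation with the pyranone, at its single para pair of methoxy groups (C3′ and C6′): electron transfer, addition of water at these carbons and loss of two methanol give the 1,4-quinone, while the hydrogen-bonded C5 phenol on the carbonyl-deactivated ring A should survive the short, cold reaction.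

Compound list

1 | 3,5-difluoroanisole | COc1cc(F)cc(F)c1 | starting material
2 | N,2-dimethoxy-N-methylacetamide | COCC(=O)N(C)OC | starting material
3 | (2,6-difluoro-4-methoxyphenyl)lithium | [Li]c1c(F)cc(OC)cc1F | intermediate
4 | 1-(2,6-difluoro-4-methoxyphenyl)-2-methoxyethanone | COCC(=O)c1c(F)cc(OC)cc1F | intermediate
5 | 1,2,3,5-tetramethoxybenzene | COc1cc(OC)c(OC)c(OC)c1 | starting material
6 | (2,3,4,6-tetramethoxyphenyl)lithium | [Li]c1c(OC)cc(OC)c(OC)c1OC | intermediate
7 | 2,3,4,6-tetramethoxybenzoic acid | COc1cc(OC)c(C(=O)O)c(OC)c1OC | intermediate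
8 | 2,3,4,6-tetramethoxybenzoyl chloride | COc1cc(OC)c(C(Cl)=O)c(OC)c1OC | intermediate
9 | 1-(2,6-difluoro-4-methoxyphenyl)-2-methoxy-3-(2,3,4,6-tetramethoxyphenyl)propane-1,3-dione (racemic, configurationally labile; keto form drawn) | COC(C(=O)c1c(F)cc(OC)cc1F)C(=O)c1c(OC)cc(OC)c(OC)c1OC | intermediate
10 | 5-fluoro-3,7-dimethoxy-2-(2,3,4,6-tetramethoxyphenyl)chromen-4-one | COc1cc(F)c2c(=O)c(OC)c(-c3c(OC)c(OC)c(OC)cc3OC)oc2c1 | intermediate
11 | 3,7-dimethoxy-5-[2-(methylsulfonyl)ethoxy]-2-(2,3,4,6-tetramethoxyphenyl)chromen-4-one | COc1cc(OCCS(C)(=O)=O)c2c(=O)c(OC)c(-c3c(OC)c(OC)c(OC)cc3OC)oc2c1 | intermediate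
12 | 5-hydroxy-3,7-dimethoxy-2-(2,3,4,6-tetramethoxyphenyl)chromen-4-one | COc1cc(O)c2c(=O)c(OC)c(-c3c(OC)c(OC)c(OC)cc3OC)oc2c1 | intermediate
13 | 2-(5-hydroxy-3,7-dimethoxy-4-oxo-4H-chromen-2-yl)-3,5-dimethoxycyclohexa-2,5-diene-1,4-dione | COC1=CC(=O)C(c2oc3cc(OC)cc(O)c3c(=O)c2OC)=C(OC)C1=O | target

Total steps: 6. Longest linear sequence: 5 steps (5 → 7 → 8 → 10 → 12 → 13).

Steps most likely to fail

Step 4. The magnesium enolate may be acylated on oxygen, or only slowly on carbon, because the acid chloride carries two ortho-methoxy groups; the diketone may also suffer retro-Claisen cleavage during the basic cyclisation. The fallback sets out from 4, with a partner made from 5 by way of 6, and comes back to the route at 9. It forms C2–C3 by aldol addition and adjusts the oxidation level afterwards. Aryllithium 6, generated as in step 2, would be quenched with DMF to give 2,3,4,6-tetramethoxybenzaldehyde F1. The lithium enolate of 4 (LiN(i-Pr)2, THF, −78 °C) would add to F1 to give 1-(2,6-difluoro-4-methoxyphenyl)-3-hydroxy-2-methoxy-3-(2,3,4,6-tetramethoxyphenyl)propan-1-one F2 as a diastereomer mixture, both isomers converging later. Dess–Martin periodinane in CH2Cl2 should oxidise F2 to diketone 9, which is cyclised with K2CO3 in DMF as in step 4 to reach 10.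

Step 5. Substitution at C5 may be slow because the pyranone carbonyl activates less strongly than a simple ketone; the elimination from ether 11 may stall, or the alkoxide may add at C2 and open ring C. The fallback sets out from 10 and comes back at 12. It brings in the oxygen as a benzyl ether and unmasks it by hydrogenolysis in place of base-induced elimination. NaOCH2Ph (PhCH2OH, NaH, THF, 0 °C to rt) should give 5-(benzyloxy)-3,7-dimethoxy-2-(2,3,4,6-tetramethoxyphenyl)chromen-4-one F3. H2 over Pd on carbon in EtOAc should then cleave the benzyl group to give 12, the tetrasubstituted C2=C3 bond being inert.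

Step 6. The free phenol ring A may be oxidised or nitrated in competition with ring B, and the acidic aqueous medium may hydrolyse the vinylogous ester methoxy groups of the quinone. The fallback sets out from 12 and comes back at 13. It masks the phenol before the oxidation. Ac2O, pyridine and DMAP should give 3,7-dimethoxy-4-oxo-2-(2,3,4,6-tetramethoxyphenyl)-4H-chromen-5-yl acetate F4. (NH4)2Ce(NO3)6 in MeCN–H2O at 0 °C should then oxidise ring B to 2-(2,4-dimethoxy-3,6-dioxocyclohexa-1,4-dien-1-yl)-3,7-dimethoxy-4-oxo-4H-chromen-5-yl acetate F5. HCl in MeOH (from AcCl) at rt should remove the acetate by transesterification to give 13; any exchange at the quinone methoxy groups is degenerate in methanol.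

Further compounds

F1 | step 4 | 2,3,4,6-tetramethoxybenzaldehyde | COc1cc(OC)c(C=O)c(OC)c1OC
F2 | step 4 | 1-(2,6-difluoro-4-methoxyphenyl)-3-hydroxy-2-methoxy-3-(2,3,4,6-tetramethoxyphenyl)propan-1-one (mixture of racemic diastereomers) | COC(C(=O)c1c(F)cc(OC)cc1F)C(O)c1c(OC)cc(OC)c(OC)c1OC
F3 | step 5 | 5-(benzyloxy)-3,7-dimethoxy-2-(2,3,4,6-tetramethoxyphenyl)chromen-4-one | COc1cc(OCc2ccccc2)c2c(=O)c(OC)c(-c3c(OC)c(OC)c(OC)cc3OC)oc2c1
F4 | step 6 | 3,7-dimethoxy-4-oxo-2-(2,3,4,6-tetramethoxyphenyl)-4H-chromen-5-yl acetate | COc1cc(OC(C)=O)c2c(=O)c(OC)c(-c3c(OC)c(OC)c(OC)cc3OC)oc2c1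
F5 | step 6 | 2-(2,4-dimethoxy-3,6-dioxocyclohexa-1,4-dien-1-yl)-3,7-dimethoxy-4-oxo-4H-chromen-5-yl acetate | COC1=CC(=O)C(c2oc3cc(OC)cc(OC(C)=O)c3c(=O)c2OC)=C(OC)C1=O
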